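**Retrosynthetic overview**
1. Cut both ester C–O bonds. This gives (2E,6E)-2,6-dimethylocta-2,6-dienedioic acid and two equivalents of one amino alcohol, (4R,4aS,6R,7S,7aR)-2,4,7-trimethyloctahydro-1H-cyclopenta[c]pyridin-6-ol.
2. The amino alcohol comes from the saturated N-methyl δ-lactam, and that from the α,β-unsaturated δ-lactam. OH-directed hydrogenation sets C4 and C4a.
3. The unsaturated lactam comes from a bicyclo[3.3.0]octenone by N-methyl insertion into its C(=O)–CH2 bond. This is a five- to six-membered ring expansion through a carbon-to-nitrogen 1,2-shift.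
4. The bicyclic enone comes from a 1,6-enyne by Pauson–Khand reaction. The enyne comes from pent-3-yn-1-ol and but-3-en-2-yl acetate by anti-crotylation, which sets C6 and C7.
5. Ring order: ring A (cyclopentanol) and ring B (cyclopentenone) form together, then ring B is enlarged to the piperidine. The diacid comes from but-3-enylcopper plus methyl but-2-ynoate, followed by cross-metathesis with methyl methacrylate.

Assumption: the (S)-SEGPHOS iridium catalyst is taken to give the (3S,4R) anti adduct in step 1. If Mosher analysis shows the antipode, (R)-SEGPHOS is used and nothing else changes.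

**Step 1**
Reactants: 1 pent-3-yn-1-ol; 2 but-3-en-2-yl acetate (racemic)
Product: 4 (3S,4R)-3-methyloct-1-en-6-yn-4-ol, via pent-3-ynal 3 (not isolated)
Conditions: [Ir(cod)Cl]2 (2.5 mol %), (S)-SEGPHOS (5 mol %), 4-cyano-3-nitrobenzoic acid (10 mol %), Cs2CO3 (20 mol %), 2 (2 equiv), THF, 90 °C
Reagents that add atoms: none
Why: Krische transfer-hydrogenative carbonyl crotylation, in which the alcohol is dehydrogenated to the aldehyde and the (E)-σ-crotyliridium species adds through a closed chair transition state, so the anti C3/C4 relationship follows from the chair and the absolute sense from the chiral bisphosphine.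

**Step 2**
Reactants: 4 (3S,4R)-3-methyloct-1-en-6-yn-4-ol
Product: 5 (5S,6S,7R)-7-hydroxy-2,6-dimethylbicyclo[3.3.0]oct-1-en-3-one
Conditions: Co2(CO)8 (10 mol %), tetramethylthiourea (60 mol %), CO (1 atm), toluene, 70 °C
Reagents that add atoms: carbon monoxide, [C-]#[O+]
Why: Intramolecular Pauson–Khand reaction of a 1,6-enyne builds both five-membered rings at once, and the allylic methyl and the carbinol OH both take exo positions in the cobaltacycle, so the new bridgehead H5 ends cis to the C6 methyl.

**Step 3**
Reactants: 5 (5S,6S,7R)-7-hydroxy-2,6-dimethylbicyclo[3.3.0]oct-1-en-3-one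
Product: 8 (6R,7S,7aS)-6-hydroxy-2,4,7-trimethyl-1,2,5,6,7,7a-hexahydro-3H-cyclopenta[c]pyridin-3-one, via Z-nitrone 6 (not isolated), via spiro-oxaziridine 7 (not isolated)
Conditions: MeNHOH·HCl (1.5 equiv), NaOAc (1.5 equiv), MeOH, 50 °C; filter, dilute with MeCN (0.01 M); hν 310 nm then 254 nm, quartz flow coil, 15 °C
Reagents that add atoms: N-methylhydroxylamine hydrochloride, CNO.Cl
Why: Proposed new method: one-flask N-methyl nitrogen insertion into a cross-conjugated cyclopentenone, a substrate class on which the photochemical nitrone/oxaziridine-to-lactam ring expansion has not been shown; condensation gives the nitrone with its N-methyl turned away from the C2 methyl (Z), light converts it to the configurationally stable spiro-oxaziridine with N-methyl syn to C4H2, and N–O homolysis then drives a stepwise radical-pair 1,2-shift from carbon to nitrogen of the C–C bond anti to the nitrogen lone pair, which is the C3–C4H2 bond and also the only one that avoids a vinyl-radical-like migrating terminus, so nitrogen enters on the CH2 side (opposite to a Beckmann rearrangement of the oxime), the six-membered ring and the N–C1 bond are formed and no stereocentre is touched; closest known reaction type: photochemical oxaziridine-to-lactam ring expansion of saturated 2-substituted cycloalkanones and the photo-Beckmann rearrangement.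

**Step 4**
Reactants: 8 (6R,7S,7aS)-6-hydroxy-2,4,7-trimethyl-1,2,5,6,7,7a-hexahydro-3H-cyclopenta[c]pyridin-3-one
Product: 9 (4R,4aR,6R,7S,7aR)-6-hydroxy-2,4,7-trimethyloctahydro-3H-cyclopenta[c]pyridin-3-one
Conditions: [Ir(cod)(PCy3)(py)]PF6 (10 mol %), H2 (10 atm), CH2Cl2, 25 °C
Reagents that add atoms: none
Why: Hydroxyl-directed homogeneous hydrogenation, in which the homoallylic C6–OH (on the face of H7a) binds the cationic iridium and both hydrogens are delivered syn to that face of the C4=C4a alkene, giving the cis ring fusion and placing the C4 methyl on the opposite face.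

**Step 5**
Reactants: 9 (4R,4aR,6R,7S,7aR)-6-hydroxy-2,4,7-trimethyloctahydro-3H-cyclopenta[c]pyridin-3-one
Product: 10 (4R,4aS,6R,7S,7aR)-2,4,7-trimethyloctahydro-1H-cyclopenta[c]pyridin-6-ol
Conditions: LiAlH4 (3 equiv), THF, 66 °C; then Na2SO4·10H2O
Reagents that add atoms: none
Why: Amide-to-amine reduction of a tertiary lactam with LiAlH4 (the alcohol rides through as its alkoxide), with no stereocentre formed or enolised.

**Step 6**
Reactants: 11 but-3-en-1-ylmagnesium bromide (0.5 M in THF); 12 methyl but-2-ynoate
Product: 15 methyl (2E)-3-methylhepta-2,6-dienoate, via but-3-enylcopper 13 (not isolated), via alkenylcopper adduct 14 (not isolated)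
Conditions: CuBr·SMe2 (1.2 equiv), 11 (1.2 equiv), THF, −40 °C; 12, −78 °C; sat. aq. NH4Cl, −78 °C to 23 °C
Reagents that add atoms: none
Why: syn-Carbocupration (conjugate addition of a monoorganocopper reagent to an ynoate) puts the butenyl group and copper on the same side, and cold protonation with retention gives the E trisubstituted enoate.

**Step 7**
Reactants: 15 methyl (2E)-3-methylhepta-2,6-dienoate; 16 methyl methacrylate
Product: 17 dimethyl (2E,6E)-2,6-dimethylocta-2,6-dienedioate
Conditions: 16 (10 equiv), second-generation Hoveyda–Grubbs catalyst RuCl2(H2IMes)(=CH-2-iPrOC6H4) (5 mol %), CH2Cl2, 40 °C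
Reagents that add atoms: none
Why: Olefin cross-metathesis of a terminal alkene with an excess of a 1,1-disubstituted electron-poor alkene gives the E 2-methylenoate under thermodynamic control, while the existing trisubstituted enoate is inert to the catalyst.

**Step 8**
Reactants: 17 dimethyl (2E,6E)-2,6-dimethylocta-2,6-dienedioate
Product: 19 (2E,6E)-2,6-dimethylocta-2,6-dienedioic acid, via dilithium dicarboxylate 18 (not isolated)
Conditions: LiOH (6 equiv), THF/MeOH/H2O, 45 °C; then 1 M HCl
Reagents that add atoms: lithium hydroxide, [Li+].[OH-]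
Why: Acyl-oxygen saponification of both methyl esters, under which conjugated E enoates keep their geometry.

**Step 9**
Reactants: 19 (2E,6E)-2,6-dimethylocta-2,6-dienedioic acid; 10 (4R,4aS,6R,7S,7aR)-2,4,7-trimethyloctahydro-1H-cyclopenta[c]pyridin-6-ol
Product: 22 bis[(4R,4aS,6R,7S,7aR)-2,4,7-trimethyloctahydro-1H-cyclopenta[c]pyridin-6-yl] (2E,6E)-2,6-dimethylocta-2,6-dienedioate (CNP0240822.3), via C8 monoester 20 (not isolated), via C1 monoester 21 (not isolated)
Conditions: 10 (2.2 equiv), DCC (2.4 equiv), DMAP (0.3 equiv), CH2Cl2, 0 to 23 °C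
Reagents that add atoms: none
Why: Double Steglich esterification leaves the C6–O bond of the alcohol untouched (retention at C6), and catalytic DMAP at or below room temperature limits deconjugation or E/Z drift of the 3-methylenoate end.

**Compound list**
1 | pent-3-yn-1-ol | CC#CCCO | starting material
2 | but-3-en-2-yl acetate (racemic) | CC(OC(C)=O)C=C | starting material
3 | pent-3-ynal | CC#CCC=O | intermediate
4 | (3S,4R)-3-methyloct-1-en-6-yn-4-ol (anti) | O[C@H](CC#CC)[C@@H](C)C=C | intermediate
5 | (5S,6S,7R)-7-hydroxy-2,6-dimethylbicyclo[3.3.0]oct-1-en-3-one (H5, 6-methyl and 7-OH on one face) | O[C@@H]1CC2=C(C)C(=O)C[C@H]2[C@@H]1C | intermediate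
6 | (Z)-N-methylnitrone of 5 (nitrone O syn to C2, N-methyl syn to C4H2) | O[C@@H]1CC2=C(C)\C(=[N+](/[O-])C)C[C@H]2[C@@H]1C | intermediate
7 | spiro-oxaziridine at C3 of the bicyclooctene (N-methyl syn to C4H2; drawn with O on the face of H5; both spiro epimers converge on 8) | O[C@@H]1CC2=C(C)[C@]3(O[N@@]3C)C[C@H]2[C@@H]1C | intermediate
8 | (6R,7S,7aS)-6-hydroxy-2,4,7-trimethyl-1,2,5,6,7,7a-hexahydro-3H-cyclopenta[c]pyridin-3-one | O[C@@H]1CC2=C(C)C(=O)N(C)C[C@H]2[C@@H]1C | intermediate
9 | (4R,4aR,6R,7S,7aR)-6-hydroxy-2,4,7-trimethyloctahydro-3H-cyclopenta[c]pyridin-3-one | O[C@@H]1C[C@@H]2[C@@H](CN(C)C(=O)[C@@H]2C)[C@@H]1C | intermediate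
10 | (4R,4aS,6R,7S,7aR)-2,4,7-trimethyloctahydro-1H-cyclopenta[c]pyridin-6-ol | O[C@@H]1C[C@@H]2[C@@H](CN(C)C[C@@H]2C)[C@@H]1C | intermediate
11 | but-3-en-1-ylmagnesium bromide | C=CCC[Mg]Br | starting material
12 | methyl but-2-ynoate | CC#CC(=O)OC | starting material
13 | but-3-enylcopper | C=CCC[Cu] | intermediate
14 | methyl (2Z)-2-cuprio-3-methylhepta-2,6-dienoate (Cu cis to butenyl) | COC(=O)/C([Cu])=C(\C)CCC=C | intermediate
15 | methyl (2E)-3-methylhepta-2,6-dienoate | C/C(=C\C(=O)OC)CCC=C | intermediate
16 | methyl methacrylate | C=C(C)C(=O)OC | starting material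
17 | dimethyl (2E,6E)-2,6-dimethylocta-2,6-dienedioate | C/C(=C\C(=O)OC)CC/C=C(\C)C(=O)OC | intermediate
18 | dilithium (2E,6E)-2,6-dimethylocta-2,6-dienedioate | C/C(=C\C(=O)[O-])CC/C=C(\C)C(=O)[O-].[Li+].[Li+] | intermediate
19 | (2E,6E)-2,6-dimethylocta-2,6-dienedioic acid | C/C(=C\C(=O)O)CC/C=C(\C)C(=O)O | intermediate
20 | C8 monoester (3-methylenoate end esterified with 10) | C/C(=C\C(=O)O[C@@H]1C[C@@H]2[C@@H](CN(C)C[C@@H]2C)[C@@H]1C)CC/C=C(\C)C(=O)O | intermediate
21 | C1 monoester (2-methylenoate end esterified with 10) | C/C(=C\C(=O)O)CC/C=C(\C)C(=O)O[C@@H]1C[C@@H]2[C@@H](CN(C)C[C@@H]2C)[C@@H]1C | intermediate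
22 | CNP0240822.3, bis[(4R,4aS,6R,7S,7aR)-2,4,7-trimethyloctahydro-1H-cyclopenta[c]pyridin-6-yl] (2E,6E)-2,6-dimethylocta-2,6-dienedioate | C/C(=C\C(=O)O[C@@H]1C[C@@H]2[C@@H](CN(C)C[C@@H]2C)[C@@H]1C)CC/C=C(\C)C(=O)O[C@@H]1C[C@@H]2[C@@H](CN(C)C[C@@H]2C)[C@@H]1C | target

**Totals**
Total step count: 9. Longest linear sequence: 6 (steps 1, 2, 3, 4, 5 and 9).

**Three steps most likely to fail**

Step 3 (the proposed new step). Three things could go wrong:
- The nitrone may scramble its geometry under light.
- The alkenyl oxaziridine may take other N–O cleavage paths.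
- Lactam 8 may suffer secondary photolysis at 254 nm.

The fallback uses only known chemistry on the saturated ketone, the substrate class for which CH2 migration is established. It sets out from 5.
- Hydrogenation (H2, 1 atm, Pd/C, EtOAc) gives the saturated ketone (1R,2R,5R,6S,7R)-7-hydroxy-2,6-dimethylbicyclo[3.3.0]octan-3-one F1. Strain in the five-five system enforces the cis fusion, and syn addition places the C2 methyl endo.
- Condensation with MeNH2 (4 Å sieves, THF, 0 °C) gives the (E)-N-methylimine F2.
- mCPBA (CH2Cl2, −78 °C) gives the isolable spiro-oxaziridine F3, with N-methyl syn to CH2.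
- Photolysis at 254 nm (MeCN, quartz) expands the ring.

The fallback comes back to the route at 9, so step 4 is no longer needed.

Step 4. The alkene is tetrasubstituted and electron-poor, so it may be too unreactive. Without the OH direction, the six-five system could also give the trans fusion. The fallback sets out from 8 and swaps the order of reductions.
- AlH3 (from LiAlH4 and AlCl3, THF, 0 °C) takes the lactam to the allylic amine (6R,7S,7aS)-2,4,7-trimethyl-2,3,5,6,7,7a-hexahydro-1H-cyclopenta[c]pyridin-6-ol F4. Its isolated tetrasubstituted alkene is the standard substrate for OH-directed hydrogenation.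
- Hydrogenation uses [Ir(cod)(PCy3)(py)][B(3,5-(CF3)2C6H3)4] and H2 (50 atm) in CH2Cl2. HBF4·OEt2 (1.05 equiv) keeps the amine protonated and off the metal. A basic work-up follows.

The fallback comes back to the route at 10, so step 5 is no longer needed.

Step 1. The transient β,γ-alkynyl aldehyde may isomerise to the allenal, or the internal alkyne may interfere with the iridium hydride. The fallback sets out from 1 and replaces redox-neutral catalysis with a stoichiometric chiral allylborane.
- Dess–Martin periodinane (NaHCO3, CH2Cl2, 0 °C) gives pent-3-ynal 3, used cold and crude.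
- The aldehyde is added at −78 °C to (E)-crotyldiisopinocampheylborane. This reagent is made from trans-but-2-ene, n-BuLi/KOtBu, (−)-Ipc2BOMe and BF3·OEt2.
- NaOH/H2O2 work-up completes the Brown anti-crotylboration, which attacks the Si face through a closed chair.

The fallback comes back to the route at 4.

**Further compounds**
F0 | step 1 | none | none
F1 | step 3 | (1R,2R,5R,6S,7R)-7-hydroxy-2,6-dimethylbicyclo[3.3.0]octan-3-one | O[C@@H]1C[C@@H]2[C@@H](CC(=O)[C@@H]2C)[C@@H]1C
F2 | step 3 | (E)-N-methylimine of F1 (N-methyl syn to C4H2) | O[C@@H]1C[C@@H]2[C@@H](C/C(=N\C)[C@@H]2C)[C@@H]1C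
F3 | step 3 | spiro-oxaziridine of F1 (O on the convex face, N-methyl syn to C4H2) | O[C@@H]1C[C@@H]2[C@@H](C[C@@]3(O[N@@]3C)[C@@H]2C)[C@@H]1C
F4 | step 4 | (6R,7S,7aS)-2,4,7-trimethyl-2,3,5,6,7,7a-hexahydro-1H-cyclopenta[c]pyridin-6-ol | O[C@@H]1CC2=C(C)CN(C)C[C@H]2[C@@H]1C
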